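**Plan**
- Retrosynthesis cuts, in this order: the C2'–C1'' bond (geranyl on ring B), the two O–Si bonds, the C2–C3 bond of ring C, the exocyclic C=CH2 bond of an enol acetal, the C6–prenyl bond (back to an O5 1,1-dimethylallyl ether), and the two acetal C–O bonds at C2.
- Enabling feature: C2 is bonded to O1 and to ring B (4'-OMe para to C1'), so it is an acetal-type carbon that ionises easily, and C3–C4(=O) is the enol of a methyl ketone on ring A. The C2–C3 bond can therefore be made by enol-to-oxocarbenium recombination while O1–C2 is already in place.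
- Forward: rings A and B are bought. A temporary 1,3-dioxinone ring is closed first on symmetric 2,4,6-trihydroxybenzoic acid with O-silyl isovanillin. Ring A is then dressed (7-OMe, C6 prenyl by Claisen shift from O5, 5-OTBS) and the lactone is methylenated.
- Ring C arises when the racemic enol acetal rearranges (O-to-C shift, the dioxine ring is lost); desilylation and ortho-geranylation at C2' finish the chain.
- Stereochemistry: the only stereocentre, C2 (S), is set in the rearrangement by the chiral counter-anion; the E alkene of the geranyl group is taken from geraniol.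

Key step: step 9

Assumption: the sense of induction of the chiral acid cannot be predicted for this new substrate; one calibration run should settle which antipode gives 2S.

**Step 1**
Reactants: 1 isovanillin (3-hydroxy-4-methoxybenzaldehyde)
Product: 2 4-methoxy-3-(triisopropylsilyloxy)benzaldehyde
Conditions: TIPSCl, imidazole, DMF, rt
Reagents that add atoms: triisopropylsilyl chloride, CC(C)[Si](Cl)(C(C)C)C(C)C
Why: Standard phenol silylation (silyl chloride/imidazole); the bulky triisopropylsilyl ether is chosen for the 3'-oxygen because it should outlast DBU, semihydrogenation, heating, the titanium reagent and the acid of step 9 and still leave with fluoride in step 10.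

**Step 2**
Reactants: 3 2,4,6-trihydroxybenzoic acid; 2 4-methoxy-3-(triisopropylsilyloxy)benzaldehyde
Product: 6 rac-5,7-dihydroxy-2-[4-methoxy-3-(triisopropylsilyloxy)phenyl]-4H-1,3-benzodioxin-4-one, via persilylated acid 4 (not isolated), via bis-silyl benzodioxinone 5 (not isolated)
Conditions: HMDS, TMSCl (cat.), THF, 50 °C, then evaporation; 2, TMSOTf (10 mol%), CH2Cl2, −78 to −20 °C; aq. citric acid, THF, 0 °C
Reagents that add atoms: none
Why: Silyl-triflate-catalysed acetalisation of a silyl ester/silyl ether pair with an aldehyde (the method used for 1,3-dioxan-4-ones from silylated hydroxy acids) should close the acylal at low temperature without C-alkylation of the electron-rich ring; the acid is symmetric about its C1–C4 axis, so only one benzodioxinone can form, and its acetal carbon is racemic by design.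

**Step 3**
Reactants: 6 rac-5,7-dihydroxy-2-[4-methoxy-3-(triisopropylsilyloxy)phenyl]-4H-1,3-benzodioxin-4-one
Product: 7 rac-5-hydroxy-7-methoxy-2-[4-methoxy-3-(triisopropylsilyloxy)phenyl]-4H-1,3-benzodioxin-4-one
Conditions: MeOH, PPh3, DIAD, THF, 0 °C to rt
Reagents that add atoms: methanol, CO
Why: Mitsunobu etherification should methylate only the 7-OH, the more acidic and unencumbered phenol (para to the carbonyl), while the 5-OH is held in a hydrogen bond to the lactone carbonyl.

**Step 4**
Reactants: 7 rac-5-hydroxy-7-methoxy-2-[4-methoxy-3-(triisopropylsilyloxy)phenyl]-4H-1,3-benzodioxin-4-one; 8 2-methylbut-3-yn-2-ol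
Product: 10 rac-7-methoxy-2-[4-methoxy-3-(triisopropylsilyloxy)phenyl]-5-[(2-methylbut-3-yn-2-yl)oxy]-4H-1,3-benzodioxin-4-one, via propargylic trifluoroacetate 9 (not isolated)
Conditions: 8, (CF3CO)2O, DBU, MeCN, −5 °C; then 7, DBU, CuCl2·2H2O (cat.), MeCN, −5 to 0 °C
Reagents that add atoms: none
Why: Copper-catalysed propargylic substitution of the tertiary trifluoroacetate by the DBU phenoxide is the standard entry to aryl 1,1-dimethylpropargyl ethers; with O7 methylated, the 5-OH is the only nucleophile left.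

**Step 5**
Reactants: 10 rac-7-methoxy-2-[4-methoxy-3-(triisopropylsilyloxy)phenyl]-5-[(2-methylbut-3-yn-2-yl)oxy]-4H-1,3-benzodioxin-4-one
Product: 11 rac-7-methoxy-2-[4-methoxy-3-(triisopropylsilyloxy)phenyl]-5-[(2-methylbut-3-en-2-yl)oxy]-4H-1,3-benzodioxin-4-one
Conditions: H2 (1 atm), Pd/CaCO3 poisoned with Pb(OAc)2 (Lindlar catalyst), quinoline, EtOAc, rt
Reagents that add atoms: none
Why: Lindlar semihydrogenation should stop at the terminal alkene of the 1,1-dimethylallyl ether and leave the benzylic acetal and the silyl ether untouched.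

**Step 6**
Reactants: 11 rac-7-methoxy-2-[4-methoxy-3-(triisopropylsilyloxy)phenyl]-5-[(2-methylbut-3-en-2-yl)oxy]-4H-1,3-benzodioxin-4-one
Product: 13 rac-5-hydroxy-7-methoxy-2-[4-methoxy-3-(triisopropylsilyloxy)phenyl]-6-(3-methylbut-2-en-1-yl)-4H-1,3-benzodioxin-4-one, via ortho-dienone 12 (not isolated)
Conditions: toluene, 110 °C (base-washed glass)
Reagents that add atoms: none
Why: Aromatic Claisen rearrangement ([3,3] shift) of the tertiary allyl aryl ether should deliver a normal prenyl group to C6, the only ortho carbon of O5 that bears hydrogen (C4a is the ring fusion), and dienone 12 then tautomerises to the phenol; such ethers rearrange well below the temperature at which the benzodioxinone would fragment.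

**Step 7**
Reactants: 13 rac-5-hydroxy-7-methoxy-2-[4-methoxy-3-(triisopropylsilyloxy)phenyl]-6-(3-methylbut-2-en-1-yl)-4H-1,3-benzodioxin-4-one
Product: 14 rac-5-(tert-butyldimethylsilyloxy)-7-methoxy-2-[4-methoxy-3-(triisopropylsilyloxy)phenyl]-6-(3-methylbut-2-en-1-yl)-4H-1,3-benzodioxin-4-one
Conditions: TBSOTf, 2,6-lutidine, CH2Cl2, −78 to 0 °C
Reagents that add atoms: tert-butyldimethylsilyl triflate, CC(C)(C)[Si](C)(C)OS(=O)(=O)C(F)(F)F
Why: Silyl triflate with a hindered pyridine base is the usual way to silylate a hindered, hydrogen-bonded phenol; the cold, buffered medium should spare the acylal and prevent acid-induced chroman formation from the ortho-prenyl phenol.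

**Step 8**
Reactants: 14 rac-5-(tert-butyldimethylsilyloxy)-7-methoxy-2-[4-methoxy-3-(triisopropylsilyloxy)phenyl]-6-(3-methylbut-2-en-1-yl)-4H-1,3-benzodioxin-4-one
Product: 15 rac-5-(tert-butyldimethylsilyloxy)-7-methoxy-2-[4-methoxy-3-(triisopropylsilyloxy)phenyl]-4-methylidene-6-(3-methylbut-2-en-1-yl)-4H-1,3-benzodioxine
Conditions: Cp2TiMe2, toluene, 65 °C, dark; filtration through basic Al2O3
Reagents that add atoms: dimethyltitanocene, C[Ti](C)(C1C=CC=C1)C1C=CC=C1
Why: Petasis methylenation of the lactone carbonyl (Cp2Ti=CH2 formed thermally, carbonyl olefination) is the established way from 1,3-dioxan-4-ones to the enol acetals used in Petasis–Ferrier rearrangements; the reagent is neither acidic nor basic, so the acetal, both silyl ethers and the prenyl alkene should survive.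

**Step 9**
Reactants: 15 rac-5-(tert-butyldimethylsilyloxy)-7-methoxy-2-[4-methoxy-3-(triisopropylsilyloxy)phenyl]-4-methylidene-6-(3-methylbut-2-en-1-yl)-4H-1,3-benzodioxine
Product: 17 (2S)-5-(tert-butyldimethylsilyloxy)-7-methoxy-2-[4-methoxy-3-(triisopropylsilyloxy)phenyl]-6-(3-methylbut-2-en-1-yl)-2,3-dihydro-4H-chromen-4-one, via oxocarbenium enol ion pair 16 (not isolated)
Conditions: IDPi acid [imidodiphosphorimidate from two like-handed 3,3'-bis(3,5-bis(trifluoromethyl)phenyl)-1,1'-bi-2-naphthol units, P=N–SO2CF3 on both phosphorus atoms] (5 mol%, antipode chosen to give (2S)-17), 5 Å molecular sieves, CHCl3/methylcyclohexane, −40 °C; then Et3N at −40 °C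
Reagents that add atoms: none
Why: Proposed new method: the confined Brønsted acid protonates the enol-ether oxygen O3 of 15, the C2–O3 bond ionises to cation 16 (C2=O1+, stabilised by O1 and by the para-methoxy group of ring B) which carries the ring A methyl-ketone enol, and the enol carbon then attacks C2 to form the C2–C3 bond and return the proton; the closest known reactions are the Lewis-acid Petasis–Ferrier rearrangement of 4-methylene-1,3-dioxanes to tetrahydropyranones and the chiral phosphoric-acid-catalysed aza-Petasis–Ferrier rearrangement of hemiaminal vinyl ethers. Ring C (O1, C2, C3, C4, C4a, C8a) closes in a 6-(enolendo)-endo-trig mode. Both enantiomers of 15 give the same planar cation, so C2 is set only in the C–C bond formation, where the enol OH is hydrogen-bonded to the chiral anion and the enol carbon must reach the Si face of C2 to give 2S. The step needs C-attack by the tethered enol to win over return to the acetal, hydrolysis and alkene participation: O-return only recycles substrate, water is excluded by molecular sieves, the 5-O-silyl group keeps the peri phenol from trapping the cation, and the one alkene that could reach C2 in a Prins closure, a 2'-geranyl chain, is left off until step 11 while the C6 prenyl group is out of reach. Low temperature and the amine quench before warming should protect the 4'-methoxybenzylic C2–O1 bond of the product from acid-induced racemisation.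

**Step 10**
Reactants: 17 (2S)-5-(tert-butyldimethylsilyloxy)-7-methoxy-2-[4-methoxy-3-(triisopropylsilyloxy)phenyl]-6-(3-methylbut-2-en-1-yl)-2,3-dihydro-4H-chromen-4-one
Product: 18 (2S)-5-hydroxy-2-(3-hydroxy-4-methoxyphenyl)-7-methoxy-6-(3-methylbut-2-en-1-yl)-2,3-dihydro-4H-chromen-4-one
Conditions: TBAF, AcOH (1:1), THF, 0 °C
Reagents that add atoms: none
Why: Fluoride-induced cleavage of both aryl silyl ethers; acetic acid buffering keeps the medium from turning basic, so the flavanone should not open to the chalcone and C2 should keep its configuration.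

**Step 11**
Reactants: 18 (2S)-5-hydroxy-2-(3-hydroxy-4-methoxyphenyl)-7-methoxy-6-(3-methylbut-2-en-1-yl)-2,3-dihydro-4H-chromen-4-one; 19 geraniol
Product: 20 (2S)-2-{2-[(2E)-3,7-dimethylocta-2,6-dien-1-yl]-3-hydroxy-4-methoxyphenyl}-5-hydroxy-7-methoxy-6-(3-methylbut-2-en-1-yl)-2,3-dihydro-4H-chromen-4-one
Conditions: 19, acidic Al2O3, ClCH2CH2Cl, reflux
Reagents that add atoms: none
Why: Alumina-promoted ortho-selective Friedel–Crafts allylation of a phenol with an allylic alcohol should place the geranyl group at C2', the only free ortho carbon of the 3'-OH (C4' carries OMe; both ortho carbons of the hydrogen-bonded 5-OH are occupied), with attack through the primary terminus keeping the E alkene; C2 is not involved.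

**Compound list**
1 | isovanillin (3-hydroxy-4-methoxybenzaldehyde) | COc1ccc(C=O)cc1O | starting material
2 | 4-methoxy-3-(triisopropylsilyloxy)benzaldehyde | COc1ccc(C=O)cc1O[Si](C(C)C)(C(C)C)C(C)C | intermediate
3 | 2,4,6-trihydroxybenzoic acid | OC(=O)c1c(O)cc(O)cc1O | starting material
4 | trimethylsilyl 2,4,6-tris(trimethylsilyloxy)benzoate | C[Si](C)(C)OC(=O)c1c(O[Si](C)(C)C)cc(O[Si](C)(C)C)cc1O[Si](C)(C)C | intermediate
5 | rac-2-[4-methoxy-3-(triisopropylsilyloxy)phenyl]-5,7-bis(trimethylsilyloxy)-4H-1,3-benzodioxin-4-one | O=C1OC(c2ccc(OC)c(O[Si](C(C)C)(C(C)C)C(C)C)c2)Oc2cc(O[Si](C)(C)C)cc(O[Si](C)(C)C)c12 | intermediate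
6 | rac-5,7-dihydroxy-2-[4-methoxy-3-(triisopropylsilyloxy)phenyl]-4H-1,3-benzodioxin-4-one | O=C1OC(c2ccc(OC)c(O[Si](C(C)C)(C(C)C)C(C)C)c2)Oc2cc(O)cc(O)c12 | intermediate
7 | rac-5-hydroxy-7-methoxy-2-[4-methoxy-3-(triisopropylsilyloxy)phenyl]-4H-1,3-benzodioxin-4-one | O=C1OC(c2ccc(OC)c(O[Si](C(C)C)(C(C)C)C(C)C)c2)Oc2cc(OC)cc(O)c12 | intermediate
8 | 2-methylbut-3-yn-2-ol | CC(C)(O)C#C | starting material
9 | 2-methylbut-3-yn-2-yl trifluoroacetate | CC(C)(OC(=O)C(F)(F)F)C#C | intermediate
10 | rac-7-methoxy-2-[4-methoxy-3-(triisopropylsilyloxy)phenyl]-5-[(2-methylbut-3-yn-2-yl)oxy]-4H-1,3-benzodioxin-4-one | O=C1OC(c2ccc(OC)c(O[Si](C(C)C)(C(C)C)C(C)C)c2)Oc2cc(OC)cc(OC(C)(C)C#C)c12 | intermediate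
11 | rac-7-methoxy-2-[4-methoxy-3-(triisopropylsilyloxy)phenyl]-5-[(2-methylbut-3-en-2-yl)oxy]-4H-1,3-benzodioxin-4-one | O=C1OC(c2ccc(OC)c(O[Si](C(C)C)(C(C)C)C(C)C)c2)Oc2cc(OC)cc(OC(C)(C)C=C)c12 | intermediate
12 | 7-methoxy-2-[4-methoxy-3-(triisopropylsilyloxy)phenyl]-6-(3-methylbut-2-en-1-yl)-4H-1,3-benzodioxine-4,5(6H)-dione (ortho-dienone, mixture of diastereomers) | O=C1OC(c2ccc(OC)c(O[Si](C(C)C)(C(C)C)C(C)C)c2)OC2=C1C(=O)C(CC=C(C)C)C(OC)=C2 | intermediate
13 | rac-5-hydroxy-7-methoxy-2-[4-methoxy-3-(triisopropylsilyloxy)phenyl]-6-(3-methylbut-2-en-1-yl)-4H-1,3-benzodioxin-4-one | O=C1OC(c2ccc(OC)c(O[Si](C(C)C)(C(C)C)C(C)C)c2)Oc2cc(OC)c(CC=C(C)C)c(O)c12 | intermediate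
14 | rac-5-(tert-butyldimethylsilyloxy)-7-methoxy-2-[4-methoxy-3-(triisopropylsilyloxy)phenyl]-6-(3-methylbut-2-en-1-yl)-4H-1,3-benzodioxin-4-one | O=C1OC(c2ccc(OC)c(O[Si](C(C)C)(C(C)C)C(C)C)c2)Oc2cc(OC)c(CC=C(C)C)c(O[Si](C)(C)C(C)(C)C)c12 | intermediate
15 | rac-5-(tert-butyldimethylsilyloxy)-7-methoxy-2-[4-methoxy-3-(triisopropylsilyloxy)phenyl]-4-methylidene-6-(3-methylbut-2-en-1-yl)-4H-1,3-benzodioxine | C=C1OC(c2ccc(OC)c(O[Si](C(C)C)(C(C)C)C(C)C)c2)Oc2cc(OC)c(CC=C(C)C)c(O[Si](C)(C)C(C)(C)C)c12 | intermediate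
16 | [3-(tert-butyldimethylsilyloxy)-2-(1-hydroxyethenyl)-5-methoxy-4-(3-methylbut-2-en-1-yl)phenyl]{[4-methoxy-3-(triisopropylsilyloxy)phenyl]methylidene}oxonium (cation of the ion pair; counter-ion is the catalyst anion) | C=C(O)c1c(O[Si](C)(C)C(C)(C)C)c(CC=C(C)C)c(OC)cc1[O+]=Cc1ccc(OC)c(O[Si](C(C)C)(C(C)C)C(C)C)c1 | intermediate
17 | (2S)-5-(tert-butyldimethylsilyloxy)-7-methoxy-2-[4-methoxy-3-(triisopropylsilyloxy)phenyl]-6-(3-methylbut-2-en-1-yl)-2,3-dihydro-4H-chromen-4-one | COc1ccc([C@@H]2CC(=O)c3c(cc(OC)c(CC=C(C)C)c3O[Si](C)(C)C(C)(C)C)O2)cc1O[Si](C(C)C)(C(C)C)C(C)C | intermediate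
18 | (2S)-5-hydroxy-2-(3-hydroxy-4-methoxyphenyl)-7-methoxy-6-(3-methylbut-2-en-1-yl)-2,3-dihydro-4H-chromen-4-one | COc1ccc([C@@H]2CC(=O)c3c(cc(OC)c(CC=C(C)C)c3O)O2)cc1O | intermediate
19 | geraniol ((2E)-3,7-dimethylocta-2,6-dien-1-ol) | OC/C=C(\C)CCC=C(C)C | starting material
20 | (2S)-2-{2-[(2E)-3,7-dimethylocta-2,6-dien-1-yl]-3-hydroxy-4-methoxyphenyl}-5-hydroxy-7-methoxy-6-(3-methylbut-2-en-1-yl)-2,3-dihydro-4H-chromen-4-one | COc1ccc([C@@H]2CC(=O)c3c(cc(OC)c(CC=C(C)C)c3O)O2)c(C/C=C(\C)CCC=C(C)C)c1O | target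

**Totals**
Total step count: 11
Longest linear sequence: 11 steps (1 to 20 through steps 1–11; 10 steps from 3)

**Steps most likely to fail**

Step 9. Two processes threaten it: C-protonation of the enol ether followed by capture of traces of water, which hydrolyses the acetal instead of recombining it, and insufficient discrimination of the two faces of C2 inside the ion pair. The fallback uses known chemistry, sets out from 15 and comes back at 18. Deliberate hydrolysis of 15 (PPTS, wet THF) should give the methyl ketone 1-[2-(tert-butyldimethylsilyloxy)-6-hydroxy-4-methoxy-3-(3-methylbut-2-en-1-yl)phenyl]ethan-1-one F1 and return aldehyde 2. Heating with Me2NCH(OMe)2 should give the enaminone (E)-1-[2-(tert-butyldimethylsilyloxy)-6-hydroxy-4-methoxy-3-(3-methylbut-2-en-1-yl)phenyl]-3-(dimethylamino)prop-2-en-1-one F2, which should close under acid (TsOH, CH2Cl2) to 5-(tert-butyldimethylsilyloxy)-7-methoxy-6-(3-methylbut-2-en-1-yl)-4H-chromen-4-one F3. Asymmetric conjugate addition of commercial (3-hydroxy-4-methoxyphenyl)boronic acid (COc1ccc(B(O)O)cc1O), catalysed by Pd(OCOCF3)2 and the antipode of 4-tert-butyl-2-(pyridin-2-yl)-4,5-dihydrooxazole that delivers 2S (NH4PF6, H2O, ClCH2CH2Cl, 60 °C), should give (2S)-5-(tert-butyldimethylsilyloxy)-2-(3-hydroxy-4-methoxyphenyl)-7-methoxy-6-(3-methylbut-2-en-1-yl)-2,3-dihydro-4H-chromen-4-one F4. Desilylation under the conditions of step 10 then gives 18.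

Step 11. The C2' position lies between the hydroxyl group and the benzylic carbon and is only activated by one oxygen, so alkylation may drift to the para carbon C6' or to C8 of ring A; prolonged heating on acidic alumina may also erode the C2 configuration through reversible opening of ring C. The fallback sets out from 18 and arrives at 20. Mitsunobu coupling with geraniol 19 (PPh3, DIAD, THF, 0 °C) should etherify only the free 3'-OH and give (2S)-2-{3-[(2E)-3,7-dimethylocta-2,6-dien-1-yloxy]-4-methoxyphenyl}-5-hydroxy-7-methoxy-6-(3-methylbut-2-en-1-yl)-2,3-dihydro-4H-chromen-4-one F5. A [1,3] oxygen-to-carbon shift of the geranyl group on magnesium silicate MgSiO3 (Florisil) in toluene at mild temperature should then move it to C2', the only free ortho carbon, to give 20.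

Step 8. The lactone carbonyl is electron-rich and shielded by the peri silyl ether that the C6 prenyl group pushes towards it, so olefination may stall, and the electron-rich enol acetal may ionise on any acidic surface during isolation. The fallback changes the order of protection, sets out from 13 and comes back at 15. The phenol is masked as the small trimethylsilyl ether (TMSCl, Et3N, CH2Cl2) to give rac-7-methoxy-2-[4-methoxy-3-(triisopropylsilyloxy)phenyl]-6-(3-methylbut-2-en-1-yl)-5-(trimethylsilyloxy)-4H-1,3-benzodioxin-4-one F6. Methylenation with Cp2TiMe2 should then give rac-7-methoxy-2-[4-methoxy-3-(triisopropylsilyloxy)phenyl]-4-methylidene-6-(3-methylbut-2-en-1-yl)-5-(trimethylsilyloxy)-4H-1,3-benzodioxine F7. MeLi (THF, −78 °C) cleaves the aryl O–SiMe3 bond to lithium rac-7-methoxy-2-[4-methoxy-3-(triisopropylsilyloxy)phenyl]-4-methylidene-6-(3-methylbut-2-en-1-yl)-4H-1,3-benzodioxin-5-olate F8, which is not isolated and is silylated in the same flask with TBSOTf to give 15.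

**Further compounds**
F1 | step 9 | 1-[2-(tert-butyldimethylsilyloxy)-6-hydroxy-4-methoxy-3-(3-methylbut-2-en-1-yl)phenyl]ethan-1-one | CC(=O)c1c(O)cc(OC)c(CC=C(C)C)c1O[Si](C)(C)C(C)(C)C
F2 | step 9 | (E)-1-[2-(tert-butyldimethylsilyloxy)-6-hydroxy-4-methoxy-3-(3-methylbut-2-en-1-yl)phenyl]-3-(dimethylamino)prop-2-en-1-one | CN(C)/C=C/C(=O)c1c(O)cc(OC)c(CC=C(C)C)c1O[Si](C)(C)C(C)(C)C
F3 | step 9 | 5-(tert-butyldimethylsilyloxy)-7-methoxy-6-(3-methylbut-2-en-1-yl)-4H-chromen-4-one | O=c1ccoc2cc(OC)c(CC=C(C)C)c(O[Si](C)(C)C(C)(C)C)c12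
F4 | step 9 | (2S)-5-(tert-butyldimethylsilyloxy)-2-(3-hydroxy-4-methoxyphenyl)-7-methoxy-6-(3-methylbut-2-en-1-yl)-2,3-dihydro-4H-chromen-4-one | COc1ccc([C@@H]2CC(=O)c3c(cc(OC)c(CC=C(C)C)c3O[Si](C)(C)C(C)(C)C)O2)cc1O
F5 | step 11 | (2S)-2-{3-[(2E)-3,7-dimethylocta-2,6-dien-1-yloxy]-4-methoxyphenyl}-5-hydroxy-7-methoxy-6-(3-methylbut-2-en-1-yl)-2,3-dihydro-4H-chromen-4-one | COc1ccc([C@@H]2CC(=O)c3c(cc(OC)c(CC=C(C)C)c3O)O2)cc1OC/C=C(\C)CCC=C(C)C
F6 | step 8 | rac-7-methoxy-2-[4-methoxy-3-(triisopropylsilyloxy)phenyl]-6-(3-methylbut-2-en-1-yl)-5-(trimethylsilyloxy)-4H-1,3-benzodioxin-4-one | O=C1OC(c2ccc(OC)c(O[Si](C(C)C)(C(C)C)C(C)C)c2)Oc2cc(OC)c(CC=C(C)C)c(O[Si](C)(C)C)c12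
F7 | step 8 | rac-7-methoxy-2-[4-methoxy-3-(triisopropylsilyloxy)phenyl]-4-methylidene-6-(3-methylbut-2-en-1-yl)-5-(trimethylsilyloxy)-4H-1,3-benzodioxine | C=C1OC(c2ccc(OC)c(O[Si](C(C)C)(C(C)C)C(C)C)c2)Oc2cc(OC)c(CC=C(C)C)c(O[Si](C)(C)C)c12
F8 | step 8 | lithium rac-7-methoxy-2-[4-methoxy-3-(triisopropylsilyloxy)phenyl]-4-methylidene-6-(3-methylbut-2-en-1-yl)-4H-1,3-benzodioxin-5-olate | C=C1OC(c2ccc(OC)c(O[Si](C(C)C)(C(C)C)C(C)C)c2)Oc2cc(OC)c(CC=C(C)C)c([O-])c12.[Li+]
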